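## The problem

Pseudopentafuhalol D (27) is a linear chain of five benzene rings, A to E, joined by four diaryl ether bonds and carrying thirteen free phenolic hydroxyls. It has no stereocenter and no element of chirality, so only connectivity has to be controlled.

The numbering used here is:
- Ring A is a 2,4,6-trihydroxyphenyl group.
- Ring B bears the ether to ring A at B1, the ether to ring C at the adjacent B6, and hydroxyls at B3 and B5.
- Ring C is bound to ring B through C1 and to ring D through C5, with hydroxyls at C3 and C4.
- Ring D bears the ether to ring C at D1, hydrogen at D2, hydroxyls at D3, D4 and D5, and the ether to ring E at D6.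
- Ring E is 3,4,5-trihydroxyphenyl.

The ether oxygens on B6 and D6 sit on carbons flanked by two further oxygen substituents, and every ring is electron-rich, which is the unfavourable case for copper-mediated ether formation. Ring D is pentaoxygenated, a pattern without a simple building block, and its oxygens must be told apart: two are ethers to different rings, three are free. The free pyrogallol, catechol and phloroglucinol units oxidise in air under basic conditions, so all hydroxyls must travel as methyl ethers and be released last.

The opening lies in ring D. Its four contiguous oxygen-bearing carbons D3 to D6 correspond to the four carbons of a squaric ester. D2–H and D1 with its ether oxygen correspond to a two-carbon 2-aryloxyvinyl unit. Ring D can therefore be grown from a four-membered ring with every oxygen already in place.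

## Retrosynthesis

**Unmasking.** Target 27 is traced to its tridecamethyl ether 26 by cutting thirteen O–CH3 bonds. Methyl is chosen because the ring D oxygens arrive as methyl ethers from squarate 7, and rings E and A are available methylated (16, 19). BBr3 cleaves at the methyl carbon and has no sp3 carbon to attack in a diaryl ether. The forward step must be exhaustive and run without air.

**Central ether.** Ether 26 is cut at the B6–O bond into the ring CDE phenol 18 and the ring AB iodide 25. This cut divides the molecule into a three-ring and a two-ring half. It puts the nucleophilic oxygen on C1, which has two ortho hydrogens, and leaves the crowded carbon as the electrophile. The opposite polarity would need a halogen on ring C that could not be carried through the organolithium step. The forward reaction is a ligand-assisted copper coupling of an unhindered phenol with a di-ortho-substituted iodide.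

**Ring AB iodide.** Iodide 25 is traced through aniline 23 and nitro ether 22 to 2,4,6-trimethoxyphenol 19 and 1,3-difluoro-5-methoxy-2-nitrobenzene 20. Direct iodination of the parent ring AB ether would not distinguish B6 from B4 or from the two free positions of ring A. The iodine is therefore placed by ipso replacement of a nitrogen that first activates the A–O–B1 bond formation by nucleophilic aromatic substitution. The two fluorines of 20 are equivalent, so the regiochemistry is unambiguous.

**Ring E ether.** Phenol 18 comes from benzyl ether 17, which is cut at the O–E1 bond into phenol 15 and 3,4,5-trimethoxyphenylboronic acid 16. The D6 hydroxyl is the only free hydroxyl of 15, so no selectivity question arises. Benzyl on the C1 oxygen is the one group that must leave before the methyl ethers, and it leaves by hydrogenolysis. The forward step is an oxidative copper coupling of a hindered phenol with an unhindered boronic acid.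

**Ring D (key cut).** Phenol 15 is opened at the D6–D1 bond, and through dienylketene 13, to the 4-[(Z)-2-aryloxyvinyl]-4-methoxycyclobutenone 12. This removes the pentaoxygenated ring in one move and leaves a precursor whose oxygens are fixed by its origin. The alternative of five successive oxygenations of a benzene ring offers no comparable control. The forward step needs only heat, an outward rotation of the 4-methoxy group, and a 6π closure.

**Cyclobutenone.** Compound 12 is the cis semi-hydrogenation product of alkyne 11. Alkyne 11 is cut at the D2–D3 bond into a lithium aryloxyacetylide, generated from dichlorovinyl ether 6, and dimethyl squarate 7. The acetylide is preferred over a β-aryloxy vinyl-metal species because it cannot lose aryloxide by β-elimination and is made in one flask from 6. The squarate is symmetric, so addition to either carbonyl gives the same adduct. The alkoxide must be methylated so that only D6 emerges free.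

**Ring C.** Ether 6 is traced through phenol 5 and aldehyde 3 to 3-hydroxy-4,5-dimethoxybenzaldehyde 1 and trichloroethylene 2. The substitution pattern of 1 matches ring C exactly:
- the hydroxyl becomes the oxygen on C5 that is bound to D1;
- the two methoxy groups become C4 and C3;
- the formyl carbon is the site of the C1 oxygen, revealed by Baeyer–Villiger oxidation.

The two carbons of 2 become D1 and D2.

## Roads not taken

**Alternative 1:** Ring B as a doubly activated linchpin. Both ether bonds of ring B are cut. In the forward sense the cyclopentadienyl complex of divalent ruthenium A2, made from 1,2-dichloro-3,5-dimethoxybenzene and [CpRu(NCMe)3]PF6, would take up the phenoxide of 19 and then the phenoxide of 18 to give complex A1. Photolysis in MeCN would release 26.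

- Merits: substitution on a cationic arene complex runs near room temperature and is indifferent to the electron richness that hampers copper catalysis. The first substitution is well directed, since the chlorine-bearing carbon that becomes B1 is meta to both methoxy groups and next to a CH. The sequence would replace steps 9 to 12 with three operations, one fewer.
- Weak points: the second substitution must occur at a carbon ortho and para to two methoxy donors, ortho to the new aryloxy group and flanked on both sides, with the most valuable fragment as nucleophile. Ruthenium is used stoichiometrically. The alternative does nothing for ring D and still needs phenol 18.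
- Comparison: for ring B alone this road is at least as good as the chosen one and milder. The chosen plan offers catalytic copper, a halide whose position is fixed by synthesis, and a solution to the harder ring D problem. The linchpin could be grafted onto the chosen route after step 8.

**Alternative 2:** Ring B from a 2-pyrone. A carbon–carbon bond of ring B next to the ether-bearing carbon is cut. Mg(OMe)2 would open the lactone of pyrone A4, and the aryloxy-bearing carbon would reclose on the new ester carbonyl by Claisen condensation to give resorcinol A3.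

- Merits: the crowded ether oxygen of ring B is installed as a simple alkyl aryl ether before the ring exists, so no hindered coupling is needed there. The ring synthesis is polyketide-like and uses cheap reagents.
- Weak points: A3 has two equivalent hydroxyls flanking the ether, and one of them must then be arylated with ring A as the electrophile. A 2,4,6-trioxygenated aryl halide or boronic acid is about the poorest partner for copper chemistry, and the mono-arylation is statistical. The sequence is linear from ring C outward and again leaves ring D and its ether to ring E unsolved.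
- Comparison: this road handles the B6 oxygen better than the chosen plan. The chosen plan keeps ring A as a nucleophile throughout and spends its ring-forming step on the ring that cannot be bought.

**Alternative 3:** Ring A from an aryloxy triketide. A carbon–carbon bond of ring A next to its ether carbon is cut. Base would close 3,5-dioxohexanoate A6 by intramolecular Claisen condensation to the free 2-aryloxyphloroglucinol A5.

- Merits: the A–O–B ether is made by alkylation, and ring A emerges unprotected, so three fewer methyl ethers need cleaving at the end.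
- Weak points: the carbanion that must attack the ester is the least acidic one of A6. Lactonisation to a 4-hydroxy-2-pyrone and aldol closure to a resorcylate are the usual fates of such triketides. The free phloroglucinol would have to be protected again before any coupling. Ring A is the one ring obtainable in a single purchased compound (19).
- Comparison: the road is elegant but spends its key step on the easiest ring. The chosen plan reaches ring A by purchase and one substitution step.

Key step: step 6

Remark: compounds 10, 11, 12 and 14 each contain one stereocenter and are handled as racemates; it is erased when ring D becomes aromatic, and the target is achiral.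

## Route

Step 1
Reactants: 1 3-hydroxy-4,5-dimethoxybenzaldehyde; 2 trichloroethylene
Product: 3 3-{[(E)-1,2-dichloroethenyl]oxy}-4,5-dimethoxybenzaldehyde
Conditions: K2CO3, DMF, 70 °C
Reagents that add atoms: none
Why: Base converts 2 into dichloroacetylene in the flask and the phenoxide adds to it in an anti sense, which gives the (E)-1,2-dichlorovinyl ether (nucleophilic addition to a haloalkyne); the non-enolisable aldehyde is inert to carbonate.

Step 2
Reactants: 3 3-{[(E)-1,2-dichloroethenyl]oxy}-4,5-dimethoxybenzaldehyde
Product: 5 3-{[(E)-1,2-dichloroethenyl]oxy}-4,5-dimethoxyphenol, via aryl formate 4 (not isolated)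
Conditions: mCPBA, CH2Cl2, 0 °C to rt; Na2SO3 wash; K2CO3 (cat.), MeOH, 0 °C
Reagents that add atoms: 3-chloroperbenzoic acid (mCPBA), O=C(OO)c1cccc(Cl)c1
Why: Baeyer–Villiger oxidation of an electron-rich benzaldehyde, in which the aryl group with its para methoxy donor migrates; the formate is cleaved by mild methanolysis and the chlorine-deactivated enol ether should not be epoxidised.

Step 3
Reactants: 5 3-{[(E)-1,2-dichloroethenyl]oxy}-4,5-dimethoxyphenol
Product: 6 5-(benzyloxy)-1-{[(E)-1,2-dichloroethenyl]oxy}-2,3-dimethoxybenzene
Conditions: BnBr, K2CO3, DMF, rt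
Reagents that add atoms: benzyl bromide, BrCc1ccccc1
Why: Williamson etherification of an unhindered phenol; benzyl marks the C1 oxygen as the one to be freed before the methyl ethers.

Step 4
Reactants: 6 5-(benzyloxy)-1-{[(E)-1,2-dichloroethenyl]oxy}-2,3-dimethoxybenzene; 7 dimethyl squarate
Product: 11 4-{[5-(benzyloxy)-2,3-dimethoxyphenoxy]ethynyl}-2,3,4-trimethoxycyclobut-2-en-1-one (racemic), via chloroethynyl ether 8 (not isolated), via lithium aryloxyacetylide 9 (not isolated), via lithium cyclobutenolate 10 (not isolated)
Conditions: n-BuLi (2.2 equiv), THF, −78 to −40 °C; add to 7, THF, −78 °C; MeOTf, −78 to 0 °C; NaHCO3 work-up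
Reagents that add atoms: methyl trifluoromethanesulfonate, COS(=O)(=O)C(F)(F)F
Why: Dehydrochlorination and chlorine–lithium exchange turn the dichlorovinyl ether into the lithium ynolate-ether acetylide, which adds 1,2 to one carbonyl of the symmetric squarate as other lithium acetylides do; O-methylation of the tertiary alkoxide with the triflate follows in the same flask, and a basic work-up protects the acid-labile ynol ether.

Step 5
Reactants: 11 4-{[5-(benzyloxy)-2,3-dimethoxyphenoxy]ethynyl}-2,3,4-trimethoxycyclobut-2-en-1-one
Product: 12 4-[(Z)-2-(5-benzyloxy-2,3-dimethoxyphenoxy)ethenyl]-2,3,4-trimethoxycyclobut-2-en-1-one (racemic)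
Conditions: H2 (1 atm), Pd/CaCO3 poisoned with Pb(OAc)2 (Lindlar catalyst), quinoline, EtOAc, 0 °C to rt
Reagents that add atoms: none
Why: Lindlar semi-hydrogenation adds hydrogen syn to the ynol ether and stops at the (Z)-enol ether; the benzyl ether and the tetrasubstituted ring alkene are not touched by the poisoned catalyst.

Step 6
Reactants: 12 4-[(Z)-2-(5-benzyloxy-2,3-dimethoxyphenoxy)ethenyl]-2,3,4-trimethoxycyclobut-2-en-1-one
Product: 15 6-[5-(benzyloxy)-2,3-dimethoxyphenoxy]-2,3,4-trimethoxyphenol, via dienylketene 13 (not isolated), via cyclohexa-2,4-dienone 14 (not isolated)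
Conditions: degassed PhMe (0.01 M), 110 °C, Ar, base-washed glassware
Reagents that add atoms: none
Why: Heating cleaves the C1–C4 bond of the cyclobutenone by a thermal conrotatory 4π opening in which the donor methoxy group on C4 rotates outward, as oxygen substituents on this carbon do, so that the aryloxyvinyl group turns inward and the (3Z)-dienylketene 13 holds its ketene carbon next to the vinyl terminus. A disrotatory 6π electrocyclisation then joins the ketene carbon (D6) to the aryloxy-bearing vinyl carbon (D1); this is the only ring closure, it builds the six-membered carbocycle from six contiguous sp2 carbons, and its only competitor, four-membered reclosure, merely returns 12. Dienone 14 carries a hydrogen on the new sp3 carbon and enolises irreversibly to phenol 15, so the transient stereocenters of 12 and 14 vanish and no configuration has to be set. The closest known reaction is the thermal ring expansion of 4-alkenyl-4-alkoxy- and 4-alkenyl-4-hydroxycyclobutenones from squaric esters to hydroquinone mono-ethers and hydroquinones (Moore rearrangement type). Regiochemistry needs no control because the squarate is symmetric and the two-carbon unit can close only through its terminus; the selectivity that is needed is the torquoselectivity of the opening, which the 4-methoxy group secures. The (Z)-aryloxy group lies on the inner side of the closing terminus, which should be tolerable because the ketene partner is sp-hybridised and carries no inward substituent. Since the C4 oxygen is capped as a methyl ether, only the ketene oxygen emerges as a free hydroxyl, at D6, where ring E is attached next.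

Step 7
Reactants: 15 6-[5-(benzyloxy)-2,3-dimethoxyphenoxy]-2,3,4-trimethoxyphenol; 16 3,4,5-trimethoxyphenylboronic acid
Product: 17 5-(benzyloxy)-1,2-dimethoxy-3-[3,4,5-trimethoxy-2-(3,4,5-trimethoxyphenoxy)phenoxy]benzene
Conditions: Cu(OAc)2 (1.5 equiv), pyridine, 4 Å MS, CH2Cl2, dry air, rt; 16 in excess
Reagents that add atoms: none
Why: Chan–Lam coupling; the oxidative copper pathway tolerates ortho-disubstituted phenols at room temperature when the boronic acid is unhindered, and 15 has only one hydroxyl.

Step 8
Reactants: 17 5-(benzyloxy)-1,2-dimethoxy-3-[3,4,5-trimethoxy-2-(3,4,5-trimethoxyphenoxy)phenoxy]benzene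
Product: 18 3,4-dimethoxy-5-[3,4,5-trimethoxy-2-(3,4,5-trimethoxyphenoxy)phenoxy]phenol
Conditions: H2 (1 atm), Pd/C, EtOAc–MeOH, rt
Reagents that add atoms: none
Why: Hydrogenolysis of the benzyl ether; diaryl and methyl ethers are stable to these conditions.

Step 9
Reactants: 19 2,4,6-trimethoxyphenol; 20 1,3-difluoro-5-methoxy-2-nitrobenzene
Product: 22 1,5-dimethoxy-2-nitro-3-(2,4,6-trimethoxyphenoxy)benzene, via fluoronitro diaryl ether 21 (not isolated)
Conditions: K2CO3, DMF, rt to 40 °C; then NaOMe, MeOH, 60 °C
Reagents that add atoms: sodium methoxide, C[O-].[Na+]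
Why: Two successive nucleophilic aromatic substitutions of fluoride ortho to the nitro group; the two fluorines of 20 are equivalent, the first aryloxy group slows the second substitution enough for mono-arylation, and methoxide then replaces the remaining fluoride.

Step 10
Reactants: 22 1,5-dimethoxy-2-nitro-3-(2,4,6-trimethoxyphenoxy)benzene
Product: 23 2,4-dimethoxy-6-(2,4,6-trimethoxyphenoxy)aniline
Conditions: H2 (1 atm), Pd/C, EtOAc–EtOH, rt; used at once
Reagents that add atoms: none
Why: Catalytic hydrogenation of an aryl nitro group; nothing else in the molecule is reducible.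

Step 11
Reactants: 23 2,4-dimethoxy-6-(2,4,6-trimethoxyphenoxy)aniline
Product: 25 2-(2-iodo-3,5-dimethoxyphenoxy)-1,3,5-trimethoxybenzene, via arenediazonium tosylate 24 (not isolated)
Conditions: p-TsOH·H2O, NaNO2, KI, MeCN–H2O, 10 °C to rt
Reagents that add atoms: potassium iodide, [K+].[I-]
Why: Sandmeyer-type diazotisation and iodide substitution places iodine exactly on B6; both ring A positions ortho to the ether oxygen carry methoxy groups, which blocks cyclisation of the aryl intermediate to a dibenzofuran.

Step 12
Reactants: 18 3,4-dimethoxy-5-[3,4,5-trimethoxy-2-(3,4,5-trimethoxyphenoxy)phenoxy]phenol; 25 2-(2-iodo-3,5-dimethoxyphenoxy)-1,3,5-trimethoxybenzene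
Product: 26 2-[2-[3,4-dimethoxy-5-[3,4,5-trimethoxy-2-(3,4,5-trimethoxyphenoxy)phenoxy]phenoxy]-3,5-dimethoxyphenoxy]-1,3,5-trimethoxybenzene
Conditions: CuI (10 mol %), picolinic acid (20 mol %), K3PO4, DMSO, 90 °C, Ar
Reagents that add atoms: none
Why: Ullmann-type diaryl ether synthesis with a chelating carboxylate ligand, a system suited to ortho-substituted aryl iodides; the phenol partner has two free ortho positions.

Step 13
Reactants: 26 2-[2-[3,4-dimethoxy-5-[3,4,5-trimethoxy-2-(3,4,5-trimethoxyphenoxy)phenoxy]phenoxy]-3,5-dimethoxyphenoxy]-1,3,5-trimethoxybenzene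
Product: 27 pseudopentafuhalol D, 2-[2-[3,4-dihydroxy-5-[3,4,5-trihydroxy-2-(3,4,5-trihydroxyphenoxy)phenoxy]phenoxy]-3,5-dihydroxyphenoxy]benzene-1,3,5-triol
Conditions: BBr3 (excess), CH2Cl2, −78 °C to rt, Ar; then MeOH, H2O; degassed work-up
Reagents that add atoms: none
Why: Lewis-acid demethylation; bromide attacks the methyl carbon of each boron-bound aryl methyl ether, whereas the diaryl ether oxygens offer no sp3 carbon and stay intact.

## Compound list

1 | 3-hydroxy-4,5-dimethoxybenzaldehyde | COc1cc(C=O)cc(O)c1OC | starting material
2 | trichloroethylene | ClC=C(Cl)Cl | starting material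
3 | 3-{[(E)-1,2-dichloroethenyl]oxy}-4,5-dimethoxybenzaldehyde | COc1cc(C=O)cc(O/C(Cl)=C\Cl)c1OC | intermediate
4 | 3-{[(E)-1,2-dichloroethenyl]oxy}-4,5-dimethoxyphenyl formate | COc1cc(OC=O)cc(O/C(Cl)=C\Cl)c1OC | intermediate (not isolated)
5 | 3-{[(E)-1,2-dichloroethenyl]oxy}-4,5-dimethoxyphenol | COc1cc(O)cc(O/C(Cl)=C\Cl)c1OC | intermediate
6 | 5-(benzyloxy)-1-{[(E)-1,2-dichloroethenyl]oxy}-2,3-dimethoxybenzene | COc1cc(OCc2ccccc2)cc(O/C(Cl)=C\Cl)c1OC | intermediate
7 | dimethyl squarate (3,4-dimethoxycyclobut-3-ene-1,2-dione) | COC1=C(OC)C(=O)C1=O | starting material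
8 | 5-(benzyloxy)-1-[(chloroethynyl)oxy]-2,3-dimethoxybenzene | COc1cc(OCc2ccccc2)cc(OC#CCl)c1OC | intermediate (not isolated)
9 | {[5-(benzyloxy)-2,3-dimethoxyphenoxy]ethynyl}lithium | COc1cc(OCc2ccccc2)cc(OC#C[Li])c1OC | intermediate (not isolated)
10 | lithium 1-{[5-(benzyloxy)-2,3-dimethoxyphenoxy]ethynyl}-2,3-dimethoxy-4-oxocyclobut-2-en-1-olate (racemic) | COC1=C(OC)C([O-])(C#COc2cc(OCc3ccccc3)cc(OC)c2OC)C1=O.[Li+] | intermediate (not isolated)
11 | 4-{[5-(benzyloxy)-2,3-dimethoxyphenoxy]ethynyl}-2,3,4-trimethoxycyclobut-2-en-1-one (racemic) | COC1=C(OC)C(OC)(C#COc2cc(OCc3ccccc3)cc(OC)c2OC)C1=O | intermediate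
12 | 4-[(Z)-2-(5-benzyloxy-2,3-dimethoxyphenoxy)ethenyl]-2,3,4-trimethoxycyclobut-2-en-1-one (racemic) | COC1=C(OC)C(OC)(/C=C\Oc2cc(OCc3ccccc3)cc(OC)c2OC)C1=O | intermediate
13 | (3Z,5Z)-6-[5-(benzyloxy)-2,3-dimethoxyphenoxy]-2,3,4-trimethoxyhexa-1,3,5-trien-1-one | O=C=C(OC)\C(OC)=C(OC)/C=C\Oc1cc(OCc2ccccc2)cc(OC)c1OC | intermediate (not isolated)
14 | 6-[5-(benzyloxy)-2,3-dimethoxyphenoxy]-2,3,4-trimethoxycyclohexa-2,4-dien-1-one (racemic) | COC1=CC(Oc2cc(OCc3ccccc3)cc(OC)c2OC)C(=O)C(OC)=C1OC | intermediate (not isolated)
15 | 6-[5-(benzyloxy)-2,3-dimethoxyphenoxy]-2,3,4-trimethoxyphenol | COc1cc(OCc2ccccc2)cc(Oc2cc(OC)c(OC)c(OC)c2O)c1OC | intermediate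
16 | 3,4,5-trimethoxyphenylboronic acid | COc1cc(B(O)O)cc(OC)c1OC | starting material
17 | 5-(benzyloxy)-1,2-dimethoxy-3-[3,4,5-trimethoxy-2-(3,4,5-trimethoxyphenoxy)phenoxy]benzene | COc1cc(OCc2ccccc2)cc(Oc2cc(OC)c(OC)c(OC)c2Oc2cc(OC)c(OC)c(OC)c2)c1OC | intermediate
18 | 3,4-dimethoxy-5-[3,4,5-trimethoxy-2-(3,4,5-trimethoxyphenoxy)phenoxy]phenol | COc1cc(O)cc(Oc2cc(OC)c(OC)c(OC)c2Oc2cc(OC)c(OC)c(OC)c2)c1OC | intermediate
19 | 2,4,6-trimethoxyphenol | COc1cc(OC)c(O)c(OC)c1 | starting material
20 | 1,3-difluoro-5-methoxy-2-nitrobenzene | COc1cc(F)c([N+](=O)[O-])c(F)c1 | starting material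
21 | 1-fluoro-5-methoxy-2-nitro-3-(2,4,6-trimethoxyphenoxy)benzene | COc1cc(F)c([N+](=O)[O-])c(Oc2c(OC)cc(OC)cc2OC)c1 | intermediate (not isolated)
22 | 1,5-dimethoxy-2-nitro-3-(2,4,6-trimethoxyphenoxy)benzene | COc1cc(OC)c([N+](=O)[O-])c(Oc2c(OC)cc(OC)cc2OC)c1 | intermediate
23 | 2,4-dimethoxy-6-(2,4,6-trimethoxyphenoxy)aniline | COc1cc(OC)c(N)c(Oc2c(OC)cc(OC)cc2OC)c1 | intermediate
24 | 2,4-dimethoxy-6-(2,4,6-trimethoxyphenoxy)benzenediazonium 4-methylbenzenesulfonate | COc1cc(OC)c([N+]#N)c(Oc2c(OC)cc(OC)cc2OC)c1.Cc1ccc(cc1)S([O-])(=O)=O | intermediate (not isolated)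
25 | 2-(2-iodo-3,5-dimethoxyphenoxy)-1,3,5-trimethoxybenzene | COc1cc(OC)c(I)c(Oc2c(OC)cc(OC)cc2OC)c1 | intermediate
26 | 2-[2-[3,4-dimethoxy-5-[3,4,5-trimethoxy-2-(3,4,5-trimethoxyphenoxy)phenoxy]phenoxy]-3,5-dimethoxyphenoxy]-1,3,5-trimethoxybenzene | COc1cc(OC)c(Oc2cc(OC)cc(OC)c2Oc2cc(OC)c(OC)c(Oc3cc(OC)c(OC)c(OC)c3Oc3cc(OC)c(OC)c(OC)c3)c2)c(OC)c1 | intermediate
27 | pseudopentafuhalol D | Oc1cc(O)c(Oc2cc(O)cc(O)c2Oc2cc(O)c(O)c(Oc3cc(O)c(O)c(O)c3Oc3cc(O)c(O)c(O)c3)c2)c(O)c1 | target

## Step count and risks

Total: 13 steps. Longest linear sequence: 10 steps (steps 1 to 8, 12 and 13); steps 9 to 11 form the ring AB branch.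

**Step 6 (key step).** The most likely failure is a slow 6π closure, because the (Z)-aryloxy group occupies the inner position of the closing terminus. The dienylketene would then be diverted into dimerisation or capture by adventitious nucleophiles. Acid-promoted loss of the tertiary allylic methoxy group from the vinylogous acetal before ring opening and air oxidation of the electron-rich phenol are further risks.

The fallback gives up the squarate and builds the three rings by classical ether chemistry. It sets out from boronic acid 16 and returns to the route at phenol 18.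
- Compound 16 would be oxidised with alkaline H2O2 to 3,4,5-trimethoxyphenol F1 (which can also be bought).
- Copper-catalysed coupling of F1 with purchased 2-bromo-3,4,5-trimethoxybenzaldehyde (CuI, picolinic acid, K3PO4, DMSO) would give 3,4,5-trimethoxy-2-(3,4,5-trimethoxyphenoxy)benzaldehyde F2, the ortho formyl group assisting the substitution.
- Baeyer–Villiger oxidation with mCPBA and methanolysis would give 3,4,5-trimethoxy-2-(3,4,5-trimethoxyphenoxy)phenol F3, whose hydroxyl is the D1 oxygen.
- A second copper-catalysed coupling, with purchased 3-bromo-4,5-dimethoxybenzaldehyde, would give 3,4-dimethoxy-5-[3,4,5-trimethoxy-2-(3,4,5-trimethoxyphenoxy)phenoxy]benzaldehyde F4.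
- A second Baeyer–Villiger oxidation and methanolysis would deliver 18.

**Step 4.** The most likely failure is incomplete O-methylation of the hindered tertiary lithium alkoxide, or its decomposition on warming, with triflate-initiated polymerisation of THF competing.

The fallback separates the two events. It sets out from 6 and 7 and returns at 11. The addition would be quenched with aqueous NH4Cl and the alcohol isolated as 4-{[5-(benzyloxy)-2,3-dimethoxyphenoxy]ethynyl}-4-hydroxy-2,3-dimethoxycyclobut-2-en-1-one F5. F5 would then be methylated under neutral Purdie conditions (MeI, Ag2O, MeCN) to give 11.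

**Step 5.** The most likely failure is over-reduction of the electron-rich enol ether, or hydrogenolysis of the propargylic and then allylic C–OMe bond on the palladium surface.

The fallback sets the alkene geometry before the four-membered ring is attached. It sets out from 6 and returns at 12.
- Treatment of 6 with n-BuLi and a methanol quench would give 5-(benzyloxy)-1-(ethynyloxy)-2,3-dimethoxybenzene F6.
- Radical hydrostannation (Bu3SnH, AIBN), which adds anti to alkoxyacetylenes, would give tributyl{(Z)-2-[5-(benzyloxy)-2,3-dimethoxyphenoxy]ethenyl}stannane F7.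
- Tin–lithium exchange with n-BuLi at −78 °C would give {(Z)-2-[5-(benzyloxy)-2,3-dimethoxyphenoxy]ethenyl}lithium F8. In F8 the cis arrangement of lithium and aryloxy disfavours β-elimination.
- Addition of F8 to 7 and O-methylation with MeOTf in the same flask would give 12.

**Step 12.** The most likely failure is slow oxidative addition of the doubly ortho-substituted, electron-rich iodide to copper, so that protodeiodination and oxidative decay of the phenoxide win.

The fallback reverses the polarity of the bond. It sets out from 23 and 18 and returns at 26.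
- Diazonium salt 24, made as in step 11 without KI, would be hydrolysed (Cu2O, Cu(NO3)2, H2O) to 2,4-dimethoxy-6-(2,4,6-trimethoxyphenoxy)phenol F9.
- Phenol 18 would be converted with Tf2O and pyridine into 3,4-dimethoxy-5-[3,4,5-trimethoxy-2-(3,4,5-trimethoxyphenoxy)phenoxy]phenyl trifluoromethanesulfonate F10, an unhindered electrophile.
- Palladium-catalysed C–O coupling of F9 with F10 (Pd(OAc)2, 2-di-tert-butylphosphino-2′,4′,6′-triisopropylbiphenyl, K3PO4, PhMe, 100 °C) would give 26.

**Step 7.** The most likely failure is oxidation of the para-methoxyphenol 15 to a quinone by divalent copper and air, together with protodeboronation of 16 outrunning arylation of the hindered hydroxyl.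

The fallback replaces the oxidative coupling by a redox-neutral one under argon. It sets out from 15 and returns at 17. Compound 15 would be coupled with purchased 5-iodo-1,2,3-trimethoxybenzene (CuI, picolinic acid, K3PO4, DMSO, 90 °C). No new compound is made on the way (entry F0).

## Further compounds

F1 | step 6 | 3,4,5-trimethoxyphenol | COc1cc(O)cc(OC)c1OC
F2 | step 6 | 3,4,5-trimethoxy-2-(3,4,5-trimethoxyphenoxy)benzaldehyde | COc1cc(Oc2c(C=O)cc(OC)c(OC)c2OC)cc(OC)c1OC
F3 | step 6 | 3,4,5-trimethoxy-2-(3,4,5-trimethoxyphenoxy)phenol | COc1cc(Oc2c(O)cc(OC)c(OC)c2OC)cc(OC)c1OC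
F4 | step 6 | 3,4-dimethoxy-5-[3,4,5-trimethoxy-2-(3,4,5-trimethoxyphenoxy)phenoxy]benzaldehyde | COc1cc(C=O)cc(Oc2cc(OC)c(OC)c(OC)c2Oc2cc(OC)c(OC)c(OC)c2)c1OC
F5 | step 4 | 4-{[5-(benzyloxy)-2,3-dimethoxyphenoxy]ethynyl}-4-hydroxy-2,3-dimethoxycyclobut-2-en-1-one (racemic) | COC1=C(OC)C(O)(C#COc2cc(OCc3ccccc3)cc(OC)c2OC)C1=O
F6 | step 5 | 5-(benzyloxy)-1-(ethynyloxy)-2,3-dimethoxybenzene | COc1cc(OCc2ccccc2)cc(OC#C)c1OC
F7 | step 5 | tributyl{(Z)-2-[5-(benzyloxy)-2,3-dimethoxyphenoxy]ethenyl}stannane | CCCC[Sn](CCCC)(CCCC)/C=C\Oc1cc(OCc2ccccc2)cc(OC)c1OC
F8 | step 5 | {(Z)-2-[5-(benzyloxy)-2,3-dimethoxyphenoxy]ethenyl}lithium | [Li]/C=C\Oc1cc(OCc2ccccc2)cc(OC)c1OC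
F9 | step 12 | 2,4-dimethoxy-6-(2,4,6-trimethoxyphenoxy)phenol | COc1cc(OC)c(O)c(Oc2c(OC)cc(OC)cc2OC)c1
F10 | step 12 | 3,4-dimethoxy-5-[3,4,5-trimethoxy-2-(3,4,5-trimethoxyphenoxy)phenoxy]phenyl trifluoromethanesulfonate | COc1cc(OS(=O)(=O)C(F)(F)F)cc(Oc2cc(OC)c(OC)c(OC)c2Oc2cc(OC)c(OC)c(OC)c2)c1OC
F0 | step 7 | none | none
A1 | alternative 1 | cyclopentadienylruthenium hexafluorophosphate complex of tridecamethyl ether 26, bound η6 at ring B | COc1cc(OC)c(Oc2cc(OC)c(OC)c(Oc3cc(OC)c(OC)c(OC)c3Oc3cc(OC)c(OC)c(OC)c3)c2)c(Oc2c(OC)cc(OC)cc2OC)c1.[cH-]1cccc1.[Ru+2].F[P-](F)(F)(F)(F)F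
A2 | alternative 1 | (η6-1,2-dichloro-3,5-dimethoxybenzene)(cyclopentadienyl)ruthenium hexafluorophosphate | COc1cc(OC)c(Cl)c(Cl)c1.[cH-]1cccc1.[Ru+2].F[P-](F)(F)(F)(F)F
A3 | alternative 2 | 2-[3-(benzyloxy)-4,5-dimethoxyphenoxy]-5-methoxybenzene-1,3-diol | COc1cc(O)c(Oc2cc(OC)c(OC)c(OCc3ccccc3)c2)c(O)c1
A4 | alternative 2 | 6-{[3-(benzyloxy)-4,5-dimethoxyphenoxy]methyl}-4-methoxy-2H-pyran-2-one | COC1=CC(=O)OC(COc2cc(OC)c(OC)c(OCc3ccccc3)c2)=C1
A5 | alternative 3 | 2-[2-(benzyloxy)-3,5-dimethoxyphenoxy]benzene-1,3,5-triol | Oc1cc(O)c(Oc2cc(OC)cc(OC)c2OCc2ccccc2)c(O)c1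
A6 | alternative 3 | methyl 6-[2-(benzyloxy)-3,5-dimethoxyphenoxy]-3,5-dioxohexanoate | COC(=O)CC(=O)CC(=O)COc1cc(OC)cc(OC)c1OCc1ccccc1
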